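The runs were computed from invented constants, noise included.

**Given charges.** No rate constant is at hand, so the reckoning starts from what the charges allow.

| flask | substrate | reagent | free catalyst | precatalyst | remark | time |
|---|---|---|---|---|---|---|
| alder | 74 mM | 35.1 mM | 37 µM | 3.7 mM | run made earlier |  |
| flask | 37 mM | 35.1 mM | 37 µM | 3.7 mM |  | 15 d |

alder run (percent of the substrate charged)

| time / d | side product / % | target / % |
|---|---|---|
| 0.333 | 0.6 | 5.7 |
| 0.625 | 0.8 | 12.2 |
| 1.25 | 0.3 | 25.6 |
| 2.50 | 0.9 | 42.0 |
| 5.00 | 6.8 | 48.4 |

(scatter of a reading: 1 percentage point)

1. ratio of side product to target at 12 h
2. ratio of side product to target at 2.5 d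
3. ratio of side product to target at 15 d



**Alder readings.** In the alder run, target reads 48.4% at 5.00 d, close to the 47.4% that its reagent charge allows at one target per reagent. Target and side product together read 55.2%, so side product takes substrate without reagent.

**Reagent balance.** In this flask reagent is the limiting reagent by charge, 35.1 mM against 37 mM of substrate. Reagent used equals target made, and substrate used beyond that becomes side product. Once both are consumed, target equals the reagent charge and side product equals the surplus. This flask therefore has 0.0541 as its surplus ratio, the substrate charge less the reagent charge over the reagent charge, and that is the side product to target ratio at the end of the balance.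

**Opposite outcome.** For side product to outweigh target at that end, the surplus ratio has to pass 1. The alder charges give 1.11, but this flask's surplus of 1.90 mM stands far below its reagent charge. The balance gives no time, so it says nothing of the early ratios.

**The forecast.** It gives 0.03, 0.025 and 0.06, the last between 0.025 and 0.15, on the ground “capping side product at about 3 mM against about 34 mM target”. Its central value stands slightly above the surplus ratio.

**The result.** The flask gives 0.0384, 0.0191 and 0.0284.

    substrate + free catalyst → free catalyst + open intermediate (k = 280 L mol⁻¹ h⁻¹)
    second catalyst + open intermediate ⇌ catalyst intermediate (K = 11.0 L mol⁻¹, k = 8600 L mol⁻¹ h⁻¹)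
    open intermediate → side product (k = 0.0110 h⁻¹)
    reagent + catalyst intermediate → second catalyst + target (k = 1800 L mol⁻¹ h⁻¹)
    precatalyst → second catalyst (k = 0.0210 h⁻¹)

At 15.0 d, side product stands at 2.67% and target at 94.1%, while 2.4% of the substrate remains. The ratio has thus reached half of the surplus ratio 0.0541. Long after the latest time the computed ratio is 0.0541.

**Richer neighbour.** With 150 mM of substrate, the surplus ratio is 3.27, past 1. The computed ratio at 15.0 d is 2.83, below that value, with reagent at 0%.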